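The route rests on closing the β-ring between C2, the methylene beside the quaternary C1, and the carbinol carbon C3. An acyclic iodo keto aldehyde, carrying a sacrificial methyl stereocentre at C5 set by Brown crotylation, cyclises by cobalt-assisted alkylchromium addition to the aldehyde. The step exploits the C1 gem-dimethyl group: its axial methyl forces C3–O and C5–CH3 equatorial in the chair, so one operation forms the C2–C3 bond and the (3R) centre. The C6 ketone then becomes an enol triflate, which erases C5; Stille coupling and two Wittig reactions (C15 + C10 + C15) with pre-acylated end groups complete the mixed diester.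

Key step: step 6

Assumption: (R)-α-ionone is taken as purchasable in enantiopure form (otherwise the racemate is resolved by preparative chiral chromatography before step 12).

Step 1
Reactants: 1 3,3-dimethyloxetane
Product: 2 3-iodo-2,2-dimethylpropan-1-ol
Conditions: HI (57% aq), CH2Cl2, 0 °C to rt
Reagents that add atoms: hydrogen iodide, I
Why: Acid-promoted SN2 ring opening of the strained oxetane by iodide; the oxetane is symmetric, so only one iodo alcohol can form.

Step 2
Reactants: 2 3-iodo-2,2-dimethylpropan-1-ol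
Product: 3 3-iodo-2,2-dimethylpropanal
Conditions: TEMPO (10 mol %), PhI(OAc)2, CH2Cl2, rt
Reagents that add atoms: none
Why: TEMPO/PhI(OAc)2 oxidation should stop at the aldehyde, which has no alpha-hydrogen and so can neither enolise nor lose HI.

Step 3
Reactants: 3 3-iodo-2,2-dimethylpropanal
Product: 5 (3S,4S)-1-iodo-2,2,4-trimethylhex-5-en-3-ol, via borinate ester 4 (not isolated)
Conditions: pre-formed (E)-crotyl-B(Ipc)2 (Ipc groups from (+)-α-pinene), THF, −78 °C; then HOCH2CH2NH2, rt
Reagents that add atoms: (E)-crotylbis(isopinocampheyl)borane, C/C=C/CB([C@@H]1C[C@@H]2C[C@H]([C@H]1C)C2(C)C)[C@@H]1C[C@@H]2C[C@H]([C@H]1C)C2(C)C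
Why: Brown crotylboration through a closed chair transition state, in which the (E)-crotyl geometry gives the anti relationship and the Ipc groups direct attack to the Si face of the aldehyde, should set (3S,4S); the 4-methyl centre is the relay used in step 6.

Step 4
Reactants: 5 (3S,4S)-1-iodo-2,2,4-trimethylhex-5-en-3-ol
Product: 7 (3S,4S)-6-iodo-3,5,5-trimethylhexane-1,4-diol, via alkylborane 6 (not isolated)
Conditions: 9-BBN (2 equiv), THF, 0 °C to rt; then 30% H2O2, aq NaOAc, 0 °C to rt
Reagents that add atoms: hydrogen peroxide, OO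
Why: Anti-Markovnikov hydroboration of the terminal alkene with 9-BBN and buffered peroxide oxidation should give the primary alcohol without touching the stereocentres, the weakly basic buffer avoiding oxetane formation from the iodo alcohol.

Step 5
Reactants: 7 (3S,4S)-6-iodo-3,5,5-trimethylhexane-1,4-diol
Product: 9 (3S)-6-iodo-3,5,5-trimethyl-4-oxohexanal, via bis-alkoxysulfonium salt 8 (not isolated)
Conditions: (COCl)2, DMSO, CH2Cl2, −78 °C; then Et3N, −78 to −20 °C
Reagents that add atoms: none
Why: Swern oxidation activates both hydroxyls before any carbonyl exists, so the 1,4-diol should go to the keto aldehyde instead of a lactone, and the cold amine step should leave the alpha-methyl centre intact.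

Step 6
Reactants: 9 (3S)-6-iodo-3,5,5-trimethyl-4-oxohexanal
Product: 11 (4R,6S)-4-hydroxy-2,2,6-trimethylcyclohexan-1-one, via alkylchromium species 10 (not isolated)
Conditions: CrCl2 (4 equiv), CoPc (cobalt phthalocyanine, Co(C32H16N8), 10 mol %), DMF, 25–30 °C; aqueous work-up
Reagents that add atoms: none
Why: CoPc is reduced by CrCl2 to monovalent cobalt, which cleaves the neopentyl-type C–I bond of 9; the primary radical is captured by divalent chromium to give alkylchromium 10 (trivalent chromium), which adds to the aldehyde carbon as in a Takai–Utimoto alkylchromium (Nozaki–Hiyama–Kishi-type) addition, here run intramolecularly. The ring closes in a 6-exo-trig mode by forming the bond between the CH2 next to the gem-dimethyl carbon and the carbinol carbon (carotenoid C2–C3). The new carbinol centre is controlled by the (S)-methyl stereocentre alpha to the ketone: in the chair transition state the axial methyl of the gem-dimethyl group is 1,3-diaxial to both the methyl-bearing carbon and the forming carbinol carbon, so the methyl group and the chromium-bound oxygen both sit equatorial, which should give the cis (4R,6S) product, whose C4 is carotenoid C3 with the R configuration. The step needs aldehyde-over-ketone chemoselectivity, which organochromium reagents provide, and retention of the epimerisable alpha-centre, which the neutral medium secures. Any trans diastereomer is removed by chromatography before the relay centre is erased in step 8.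

Step 7
Reactants: 11 (4R,6S)-4-hydroxy-2,2,6-trimethylcyclohexan-1-one
Product: 12 (1R,5S)-3,3,5-trimethyl-4-oxocyclohexyl tetradecanoate
Conditions: myristoyl chloride, pyridine, DMAP (cat.), CH2Cl2, 0 °C to rt
Reagents that add atoms: tetradecanoyl chloride, CCCCCCCCCCCCCC(=O)Cl
Why: Nucleophile-catalysed acylation (pyridine/DMAP) of the unhindered secondary alcohol installs the final C3 acyl group without affecting a stereocentre.

Step 8
Reactants: 12 (1R,5S)-3,3,5-trimethyl-4-oxocyclohexyl tetradecanoate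
Product: 13 (1R)-3,5,5-trimethyl-4-(trifluoromethylsulfonyloxy)cyclohex-3-en-1-yl tetradecanoate
Conditions: Tf2O, 2,6-di-tert-butyl-4-methylpyridine, CH2Cl2, 0 °C to rt
Reagents that add atoms: trifluoromethanesulfonic anhydride, O=S(=O)(OS(=O)(=O)C(F)(F)F)C(F)(F)F
Why: O-Triflation of the ketone with Tf2O and a hindered pyridine base should give the enol triflate towards the only enolisable side, which fixes the C5=C6 double bond and deliberately destroys the relay stereocentre while tolerating the ester.

Step 9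
Reactants: 14 (E)-3-methylpent-2-en-4-yn-1-ol
Product: 15 (2E,4E)-3-methyl-5-(tributylstannyl)penta-2,4-dien-1-ol
Conditions: Bu3SnH, PdCl2(PPh3)2 (2 mol %), THF, 0 °C
Reagents that add atoms: tributyltin hydride, CCCC[SnH](CCCC)CCCC
Why: Palladium-catalysed syn-hydrostannation of the terminal alkyne should place tin at the terminal carbon and give the (E)-vinylstannane with the enyne geometry retained.

Step 10
Reactants: 13 (1R)-3,5,5-trimethyl-4-(trifluoromethylsulfonyloxy)cyclohex-3-en-1-yl tetradecanoate; 15 (2E,4E)-3-methyl-5-(tributylstannyl)penta-2,4-dien-1-ol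
Product: 16 (1R)-4-[(1E,3E)-5-hydroxy-3-methylpenta-1,3-dien-1-yl]-3,5,5-trimethylcyclohex-3-en-1-yl tetradecanoate
Conditions: Pd2(dba)3 (2.5 mol %), AsPh3 (20 mol %), NMP, 60 °C
Reagents that add atoms: none
Why: Stille coupling of the hindered cyclohexenyl triflate with the (E)-dienylstannane should proceed with retention of both alkene geometries and tolerate the ester and the free allylic alcohol.

Step 11
Reactants: 16 (1R)-4-[(1E,3E)-5-hydroxy-3-methylpenta-1,3-dien-1-yl]-3,5,5-trimethylcyclohex-3-en-1-yl tetradecanoate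
Product: 17 [(2E,4E)-3-methyl-5-[(4R)-2,6,6-trimethyl-4-(tetradecanoyloxy)cyclohex-1-en-1-yl]penta-2,4-dien-1-yl]triphenylphosphonium bromide
Conditions: PPh3·HBr, CH2Cl2, 0 °C to rt
Reagents that add atoms: triphenylphosphine hydrobromide, [Br-].c1ccc(cc1)[PH+](c1ccccc1)c1ccccc1
Why: Ionisation of the dienylic alcohol by HBr gives a pentadienyl cation that triphenylphosphine should trap at the primary terminus (standard phosphonium salt formation), the all-E salt being purified by crystallisation.

Step 12
Reactants: 18 (R)-α-ionone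
Product: 19 (3E)-4-[(1R,4R)-4-hydroxy-2,6,6-trimethylcyclohex-2-en-1-yl]but-3-en-2-one
Conditions: cytochrome P450 monooxygenase (P450 BM3 variant, E. coli whole cells), NADP+ (cat.), glucose dehydrogenase, D-glucose, air, phosphate buffer pH 7.5, 25 °C
Reagents that add atoms: dioxygen, O=O
Why: Allylic C–H hydroxylation by a cytochrome P450 monooxygenase should occur at C3' on the ring face anti to the C6' side chain, which gives the trans (3'R,6'R) alcohol without touching the enone.

Step 13
Reactants: 19 (3E)-4-[(1R,4R)-4-hydroxy-2,6,6-trimethylcyclohex-2-en-1-yl]but-3-en-2-one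
Product: 20 (1R,4R)-4-[(1E)-3-hydroxy-3-methylpenta-1,4-dien-1-yl]-3,5,5-trimethylcyclohex-2-en-1-ol (both epimers at the tertiary carbinol)
Conditions: CH2=CHMgBr (2.5 equiv), THF, −78 to 0 °C; aq NH4Cl
Reagents that add atoms: vinylmagnesium bromide, C=C[Mg]Br
Why: 1,2-Addition of the vinyl Grignard reagent to the enone carbonyl (the first equivalent deprotonates the 3'-OH) should give the tertiary bis-allylic alcohol, whose new centre forms as an epimer mixture and is removed in step 15.

Step 14
Reactants: 20 (1R,4R)-4-[(1E)-3-hydroxy-3-methylpenta-1,4-dien-1-yl]-3,5,5-trimethylcyclohex-2-en-1-ol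
Product: 21 (1R,4R)-4-[(1E)-3-hydroxy-3-methylpenta-1,4-dien-1-yl]-3,5,5-trimethylcyclohex-2-en-1-yl hexadecanoate
Conditions: palmitoyl chloride (1.05 equiv), pyridine, DMAP (cat.), CH2Cl2, 0 °C
Reagents that add atoms: hexadecanoyl chloride, CCCCCCCCCCCCCCCC(=O)Cl
Why: Pyridine/DMAP acylation should be selective for the secondary allylic alcohol over the tertiary one on steric grounds, with the stereocentres untouched.

Step 15
Reactants: 21 (1R,4R)-4-[(1E)-3-hydroxy-3-methylpenta-1,4-dien-1-yl]-3,5,5-trimethylcyclohex-2-en-1-yl hexadecanoate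
Product: 22 [(2E,4E)-5-[(1R,4R)-4-(hexadecanoyloxy)-2,6,6-trimethylcyclohex-2-en-1-yl]-3-methylpenta-2,4-dien-1-yl]triphenylphosphonium bromide
Conditions: PPh3·HBr, CH2Cl2, 0 °C to rt
Reagents that add atoms: triphenylphosphine hydrobromide, [Br-].c1ccc(cc1)[PH+](c1ccccc1)c1ccccc1
Why: Acid ionisation of the tertiary bis-allylic alcohol and capture of the delocalised cation by triphenylphosphine at the terminal CH2 (allylic transposition) should give the C15 phosphonium salt with the 9'E geometry predominating, the less easily ionised allylic ester staying in place.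

Step 16
Reactants: 22 [(2E,4E)-5-[(1R,4R)-4-(hexadecanoyloxy)-2,6,6-trimethylcyclohex-2-en-1-yl]-3-methylpenta-2,4-dien-1-yl]triphenylphosphonium bromide; 23 (2E,4E,6E)-2,7-dimethylocta-2,4,6-trienedial
Product: 25 (2E,4E,6E,8E,10E,12E)-13-[(1R,4R)-4-(hexadecanoyloxy)-2,6,6-trimethylcyclohex-2-en-1-yl]-2,7,11-trimethyltrideca-2,4,6,8,10,12-hexaenal, via phosphorus ylide 24 (not isolated)
Conditions: 23 (3 equiv), 1,2-epoxybutane/CH2Cl2, reflux; then heptane, reflux
Reagents that add atoms: none
Why: Wittig reaction of the ylide, generated without added base by bromide opening of the epoxide, with one aldehyde group of the excess dialdehyde should give the C25 aldehyde with the esters intact, the new 11',12' double bond being equilibrated to E by heating.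

Step 17
Reactants: 17 [(2E,4E)-3-methyl-5-[(4R)-2,6,6-trimethyl-4-(tetradecanoyloxy)cyclohex-1-en-1-yl]penta-2,4-dien-1-yl]triphenylphosphonium bromide; 25 (2E,4E,6E,8E,10E,12E)-13-[(1R,4R)-4-(hexadecanoyloxy)-2,6,6-trimethylcyclohex-2-en-1-yl]-2,7,11-trimethyltrideca-2,4,6,8,10,12-hexaenal
Product: 27 (3R,3'R,6'R)-lutein 3-O-tetradecanoate 3'-O-hexadecanoate, via phosphorus ylide 26 (not isolated)
Conditions: 1,2-epoxybutane/CH2Cl2, reflux; then heptane, reflux
Reagents that add atoms: none
Why: The second Wittig reaction under the same base-free epoxide conditions should join the two acylated halves, the sterically strained 11Z isomer being converted into the all-E target by thermal isomerisation.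

Compound list
1 | 3,3-dimethyloxetane | CC1(C)COC1 | starting material
2 | 3-iodo-2,2-dimethylpropan-1-ol | OCC(C)(C)CI | intermediate
3 | 3-iodo-2,2-dimethylpropanal | O=CC(C)(C)CI | intermediate
4 | (3S,4S)-1-iodo-2,2,4-trimethylhex-5-en-3-yl bis(isopinocampheyl)borinate | ICC(C)(C)[C@@H](OB([C@@H]1C[C@@H]2C[C@H]([C@H]1C)C2(C)C)[C@@H]1C[C@@H]2C[C@H]([C@H]1C)C2(C)C)[C@@H](C)C=C | intermediate
5 | (3S,4S)-1-iodo-2,2,4-trimethylhex-5-en-3-ol | ICC(C)(C)[C@@H](O)[C@@H](C)C=C | intermediate
6 | (3S,4S)-6-(9-borabicyclo[3.3.1]nonan-9-yl)-1-iodo-2,2,4-trimethylhexan-3-ol | ICC(C)(C)[C@@H](O)[C@@H](C)CCB1C2CCCC1CCC2 | intermediate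
7 | (3S,4S)-6-iodo-3,5,5-trimethylhexane-1,4-diol | ICC(C)(C)[C@@H](O)[C@@H](C)CCO | intermediate
8 | (3S,4S)-6-iodo-3,5,5-trimethylhexane-1,4-diyl bis(oxydimethylsulfonium) dichloride | ICC(C)(C)[C@@H](O[S+](C)C)[C@@H](C)CCO[S+](C)C.[Cl-].[Cl-] | intermediate
9 | (3S)-6-iodo-3,5,5-trimethyl-4-oxohexanal | ICC(C)(C)C(=O)[C@@H](C)CC=O | intermediate
10 | dichloro[(4S)-2,2,4-trimethyl-3,6-dioxohexyl]chromium | Cl[Cr](Cl)CC(C)(C)C(=O)[C@@H](C)CC=O | intermediate
11 | (4R,6S)-4-hydroxy-2,2,6-trimethylcyclohexan-1-one (cis) | O=C1[C@@H](C)C[C@@H](O)CC1(C)C | intermediate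
12 | (1R,5S)-3,3,5-trimethyl-4-oxocyclohexyl tetradecanoate | O=C1[C@@H](C)C[C@@H](OC(=O)CCCCCCCCCCCCC)CC1(C)C | intermediate
13 | (1R)-3,5,5-trimethyl-4-(trifluoromethylsulfonyloxy)cyclohex-3-en-1-yl tetradecanoate | FC(F)(F)S(=O)(=O)OC1=C(C)C[C@@H](OC(=O)CCCCCCCCCCCCC)CC1(C)C | intermediate
14 | (E)-3-methylpent-2-en-4-yn-1-ol | OC/C=C(C)/C#C | starting material
15 | (2E,4E)-3-methyl-5-(tributylstannyl)penta-2,4-dien-1-ol | OC/C=C(C)/C=C/[Sn](CCCC)(CCCC)CCCC | intermediate
16 | (1R)-4-[(1E,3E)-5-hydroxy-3-methylpenta-1,3-dien-1-yl]-3,5,5-trimethylcyclohex-3-en-1-yl tetradecanoate | OC/C=C(C)/C=C/C1=C(C)C[C@@H](OC(=O)CCCCCCCCCCCCC)CC1(C)C | intermediate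
17 | [(2E,4E)-3-methyl-5-[(4R)-2,6,6-trimethyl-4-(tetradecanoyloxy)cyclohex-1-en-1-yl]penta-2,4-dien-1-yl]triphenylphosphonium bromide | [Br-].c1ccccc1[P+](c1ccccc1)(c1ccccc1)C/C=C(C)/C=C/C1=C(C)C[C@@H](OC(=O)CCCCCCCCCCCCC)CC1(C)C | intermediate
18 | (R)-α-ionone, (3E)-4-[(1R)-2,6,6-trimethylcyclohex-2-en-1-yl]but-3-en-2-one | CC(=O)/C=C/[C@H]1C(C)=CCCC1(C)C | starting material
19 | (3E)-4-[(1R,4R)-4-hydroxy-2,6,6-trimethylcyclohex-2-en-1-yl]but-3-en-2-one | O[C@H]1C=C(C)[C@H](/C=C/C(C)=O)C(C)(C)C1 | intermediate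
20 | (1R,4R)-4-[(1E)-3-hydroxy-3-methylpenta-1,4-dien-1-yl]-3,5,5-trimethylcyclohex-2-en-1-ol (epimers at the tertiary carbinol) | O[C@H]1C=C(C)[C@H](/C=C/C(C)(O)C=C)C(C)(C)C1 | intermediate
21 | (1R,4R)-4-[(1E)-3-hydroxy-3-methylpenta-1,4-dien-1-yl]-3,5,5-trimethylcyclohex-2-en-1-yl hexadecanoate | CCCCCCCCCCCCCCCC(=O)O[C@H]1C=C(C)[C@H](/C=C/C(C)(O)C=C)C(C)(C)C1 | intermediate
22 | [(2E,4E)-5-[(1R,4R)-4-(hexadecanoyloxy)-2,6,6-trimethylcyclohex-2-en-1-yl]-3-methylpenta-2,4-dien-1-yl]triphenylphosphonium bromide | CCCCCCCCCCCCCCCC(=O)O[C@H]1C=C(C)[C@H](/C=C/C(C)=C/C[P+](c2ccccc2)(c2ccccc2)c2ccccc2)C(C)(C)C1.[Br-] | intermediate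
23 | (2E,4E,6E)-2,7-dimethylocta-2,4,6-trienedial | O=C/C(C)=C/C=C/C=C(C)/C=O | starting material
24 | triphenylphosphonium ylide of 22 | CCCCCCCCCCCCCCCC(=O)O[C@H]1C=C(C)[C@H](/C=C/C(C)=C/C=P(c2ccccc2)(c2ccccc2)c2ccccc2)C(C)(C)C1 | intermediate
25 | (2E,4E,6E,8E,10E,12E)-13-[(1R,4R)-4-(hexadecanoyloxy)-2,6,6-trimethylcyclohex-2-en-1-yl]-2,7,11-trimethyltrideca-2,4,6,8,10,12-hexaenal | CCCCCCCCCCCCCCCC(=O)O[C@H]1C=C(C)[C@H](/C=C/C(C)=C/C=C/C(C)=C/C=C/C=C(C)/C=O)C(C)(C)C1 | intermediate
26 | triphenylphosphonium ylide of 17 | c1ccccc1P(c1ccccc1)(c1ccccc1)=C/C=C(C)/C=C/C1=C(C)C[C@@H](OC(=O)CCCCCCCCCCCCC)CC1(C)C | intermediate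
27 | (3R,3'R,6'R)-lutein 3-O-tetradecanoate 3'-O-hexadecanoate (all-E) | CCCCCCCCCCCCCCCC(=O)O[C@H]1C=C(C)[C@H](/C=C/C(C)=C/C=C/C(C)=C/C=C/C=C(C)/C=C/C=C(C)/C=C/C2=C(C)C[C@@H](OC(=O)CCCCCCCCCCCCC)CC2(C)C)C(C)(C)C1 | target

Total step count: 17. Longest linear sequence: 11 steps (steps 1 to 8, then 10, 11 and 17).

Steps most likely to fail

Step 6. Halogen abstraction at the neopentyl-type carbon may be slower than side reactions of the aldehyde, or the chair preference may not translate into high facial selectivity at the new carbinol carbon. The fallback sets out from 9 and comes back at 11 by a stepwise polar organometallic route. Zinc insertion into the C–I bond (Zn dust activated with 1,2-dibromoethane and Me3SiCl, DMA, 40 °C) would give iodo[(4S)-2,2,4-trimethyl-3,6-dioxohexyl]zinc F1, a chelated zinc homoenolate that does not add to carbonyl groups by itself. Transmetalation with Ti(OiPr)3Cl at −30 °C should then trigger 1,2-addition to the aldehyde only, since organotitanium reagents discriminate aldehydes from ketones, through the same chair, to give 11 after aqueous work-up.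

Step 12. Low conversion, over-oxidation or insufficient regio- and facial control in the enzymatic allylic hydroxylation. The fallback sets out from 18 and comes back at 19 by protecting-group chemistry and chemical oxidation. The side-chain ketone is masked as the dioxolane (ethylene glycol, triethyl orthoformate, TsOH cat.) to give 2-methyl-2-[(E)-2-[(1R)-2,6,6-trimethylcyclohex-2-en-1-yl]ethenyl]-1,3-dioxolane F2. Allylic oxidation (t-BuOOH, aq NaOCl, MeCN, 0 °C) would give the ring enone (4R)-3,5,5-trimethyl-4-[(E)-2-(2-methyl-1,3-dioxolan-2-yl)ethenyl]cyclohex-2-en-1-one F3. Luche reduction (NaBH4, CeCl3·7H2O, MeOH, −20 °C) would give (1R,4R)-3,5,5-trimethyl-4-[(E)-2-(2-methyl-1,3-dioxolan-2-yl)ethenyl]cyclohex-2-en-1-ol F4, separated by chromatography from its 1-epimer, which can be recycled by Mitsunobu inversion. Mild ketal hydrolysis (aq oxalic acid, acetone) then returns 19.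

Step 10. Slow oxidative addition and transmetalation at the hindered triflate, with protodestannylation or homocoupling of the stannane taking over. The fallback sets out from 13 (with 14 as the side-chain source) and comes back at 16 by a boron-based union. Hydroboration of 14 with pinacolborane under Cp2ZrHCl catalysis would give (2E,4E)-3-methyl-5-(4,4,5,5-tetramethyl-1,3,2-dioxaborolan-2-yl)penta-2,4-dien-1-ol F5. This is joined to 13 by Suzuki–Miyaura coupling (Pd(OAc)2, SPhos, K3PO4, THF/H2O, 40 °C), which the fatty ester should tolerate.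

Further compounds
F1 | step 6 | iodo[(4S)-2,2,4-trimethyl-3,6-dioxohexyl]zinc | I[Zn]CC(C)(C)C(=O)[C@@H](C)CC=O
F2 | step 12 | 2-methyl-2-[(E)-2-[(1R)-2,6,6-trimethylcyclohex-2-en-1-yl]ethenyl]-1,3-dioxolane | CC1(/C=C/[C@H]2C(C)=CCCC2(C)C)OCCO1
F3 | step 12 | (4R)-3,5,5-trimethyl-4-[(E)-2-(2-methyl-1,3-dioxolan-2-yl)ethenyl]cyclohex-2-en-1-one | CC1(/C=C/[C@H]2C(C)=CC(=O)CC2(C)C)OCCO1
F4 | step 12 | (1R,4R)-3,5,5-trimethyl-4-[(E)-2-(2-methyl-1,3-dioxolan-2-yl)ethenyl]cyclohex-2-en-1-ol | O[C@H]1C=C(C)[C@H](/C=C/C2(C)OCCO2)C(C)(C)C1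
F5 | step 10 | (2E,4E)-3-methyl-5-(4,4,5,5-tetramethyl-1,3,2-dioxaborolan-2-yl)penta-2,4-dien-1-ol | OC/C=C(C)/C=C/B1OC(C)(C)C(C)(C)O1
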